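Cadinane numbering is used (C7 bears the acrylic acid, C8 the ester oxygen; ring B = C1, C6, C7, C8, C9, C10). Ring B is taken apart at C7–C8 and C1–C6 by a Diels–Alder reaction that exploits its four contiguous stereocenters and the cis C6–H/C7–H pair. The dienophile is levoglucosenone, whose cis-locked enone supplies C5, C6, C7, C11 and C12 in enantiopure form. The diene is a 1,3-bis(silyloxy)triene that carries C8–C10, C1 and the ring A chain. One operation closes ring B and sets C6, C7 and C8. The sugar acetal is later fragmented to the C12 acid and a C5 vinyl group, and metathesis closes ring A.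

Key step: step 5

Remark: C4 carries C15 (the CH2OH carbon), C10 carries the C14 methylene, C11–C13 are the acrylic acid carbons, primed numbers belong to the ester side chain; compounds 1, 3, 9, 17 and 18 are taken as commercially available.

Step 1
Reactants: 1 2-[(trimethylsilyl)methyl]prop-2-en-1-ol
Product: 2 tert-butyldiphenylsilyl ether of 1
Conditions: TBDPSCl, imidazole, CH2Cl2, rt
Reagents that add atoms: tert-butyl(chloro)diphenylsilane, CC(C)(C)[Si](Cl)(c1ccccc1)c1ccccc1
Why: Silyl ether formation at the primary allylic alcohol protects the future C15 oxygen with a group that should survive every later step; no stereocenter is formed.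

Step 2
Reactants: 2 tert-butyldiphenylsilyl ether of 1; 3 but-3-en-2-one
Product: 4 6-{[(tert-butyldiphenylsilyl)oxy]methyl}hept-6-en-2-one
Conditions: TiCl4, CH2Cl2, −78 °C
Reagents that add atoms: none
Why: Hosomi–Sakurai conjugate allylation, in which the γ-carbon of the allylsilane attacks the TiCl4-activated enone and loss of the silyl group moves the double bond, should give the methyl ketone that already holds C9, C10, C1–C4 and C15; no stereocenter is formed.

Step 3
Reactants: 4 6-{[(tert-butyldiphenylsilyl)oxy]methyl}hept-6-en-2-one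
Product: 7 (1E)-1-[(tert-butyldimethylsilyl)oxy]-7-{[(tert-butyldiphenylsilyl)oxy]methyl}octa-1,7-dien-3-one, via kinetic lithium enolate 5 (not isolated), via lithium formyl enolate 6 (not isolated)
Conditions: LDA, THF, −78 °C; CF3CH2OCHO, −78 to 0 °C; then TBSCl, 0 °C to rt
Reagents that add atoms: 2,2,2-trifluoroethyl formate, O=COCC(F)(F)F; tert-butyl(chloro)dimethylsilane, CC(C)(C)[Si](C)(C)Cl
Why: Kinetic deprotonation at the methyl group, Claisen-type C-formylation with the activated formate (this carbon becomes C8) and O-silylation of the resulting enolate should give the β-silyloxy enone, whose push–pull double bond relaxes to the more stable E form; no stereocenter is formed.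

Step 4
Reactants: 7 (1E)-1-[(tert-butyldimethylsilyl)oxy]-7-{[(tert-butyldiphenylsilyl)oxy]methyl}octa-1,7-dien-3-one
Product: 8 (1E,3Z)-1,3-bis[(tert-butyldimethylsilyl)oxy]-7-{[(tert-butyldiphenylsilyl)oxy]methyl}octa-1,3,7-triene
Conditions: TBSOTf, Et3N, Et2O, 0 °C to rt
Reagents that add atoms: tert-butyldimethylsilyl trifluoromethanesulfonate, CC(C)(C)[Si](C)(C)OS(=O)(=O)C(F)(F)F
Why: Soft enolisation of the only remaining α-CH2 (silyl enol ether formation) should give the 2-silyloxy diene with the Z enol ether, so that the ring A chain sits on the outside of the s-cis diene; no stereocenter is formed.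

Step 5
Reactants: 8 (1E,3Z)-1,3-bis[(tert-butyldimethylsilyl)oxy]-7-{[(tert-butyldiphenylsilyl)oxy]methyl}octa-1,3,7-triene; 9 (−)-levoglucosenone, (1S,5R)-6,8-dioxabicyclo[3.2.1]oct-2-en-4-one
Product: 10 endo cycloadduct (ring B closed; C6, C7, C8 as in the target; C1 epimeric)
Conditions: toluene, 90 °C, sealed tube (BHT, cat.)
Reagents that add atoms: none
Why: Thermal, concerted but asynchronous normal-demand [4+2] cycloaddition in which the nucleophilic C1 terminus of the 1,3-dioxygenated diene bonds to the enone β-carbon (C6) and the silyloxy-bearing terminus C8 to the α-carbon (C7); the closest known reaction type is the Diels–Alder reaction of 1-alkoxy-3-silyloxy dienes with cyclic enones, and levoglucosenone is an established chiral dienophile. Ring B (C1, C6, C7, C8, C9, C10) is closed in the suprafacial [4+2] mode by the C7–C8 and C1–C6 bonds, and no other ring forms. C6 and C7 are set by approach to the enone face opposite the 1,6-anhydro bridge, and because the dienophile is a cis-locked ring alkene their hydrogens must end up cis, which is what places the C7 substituent axial on ring B in the target. C8 is set by the endo orientation of the ketone together with the E enol ether, which puts the C8 oxygen cis to the C7–C11 bond. C1 is formed cis to C5 in the same endo transition state and is corrected in step 6. The step needs regio-, face- and endo-selectivity: the donor pattern of the diene secures the first, the bridge the second, and the third rests on secondary orbital overlap against some steric pressure from C5.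

Step 6
Reactants: 10 endo cycloadduct
Product: 12 diketone with the C1 chain trans to C5 (C10 and C11 ketones; C8-OTBS), via all-cis diketone 11 (not isolated)
Conditions: 1 M HCl, THF, 0 °C; then DBU (0.1 equiv), CH2Cl2, 0 °C to rt
Reagents that add atoms: none
Why: Mild acid hydrolysis of the silyl enol ether gives the C10 ketone by protonation at C9, and base-mediated enolisation then epimerises C1 under thermodynamic control, because in the ring B chair fixed by the sugar ring the C1 chain of 11 is axial and 1,3-diaxial to the C7–C11 bond whereas in 12 it is equatorial.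

Step 7
Reactants: 12 diketone with the C1 chain trans to C5
Product: 13 bis-methylene acetal (C10=C14 and C11=C13 in place)
Conditions: Zn, CH2Br2, TiCl4, THF/CH2Cl2, 0 °C to rt
Reagents that add atoms: dibromomethane, BrCBr
Why: Lombardo methylenation converts both ketones into 1,1-disubstituted alkenes under non-basic conditions, so the stereocenters α to the carbonyl groups (C1, C7) and the β-silyloxy group at C8 should not be disturbed.

Step 8
Reactants: 13 bis-methylene acetal
Product: 14 methyl pyranoside with free C5-CH2OH (anomeric mixture at C12)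
Conditions: pyridinium p-toluenesulfonate (cat.), MeOH, 45 °C
Reagents that add atoms: methanol, CO
Why: Acid-catalysed transacetalisation, in which the allylic acetal ionises to an oxocarbenium ion that methanol captures, should open the strained anhydro bridge and free the primary hydroxyl while the C8 oxygen stays silylated and cannot take part; the new anomeric center is left as a mixture because C12 becomes sp2 later.

Step 9
Reactants: 14 methyl pyranoside with free C5-CH2OH
Product: 15 primary iodide
Conditions: I2, PPh3, imidazole, THF, 0 °C to rt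
Reagents that add atoms: iodine, II
Why: Garegg–Samuelsson iodination (SN2 displacement of the alkoxyphosphonium ion by iodide) converts the only free hydroxyl, a primary one, into the iodide needed for the later fragmentation; no stereocenter is touched.

Step 10
Reactants: 15 primary iodide
Product: 16 C8 alcohol
Conditions: HF·pyridine, pyridine, THF, 0 °C
Reagents that add atoms: none
Why: Chemoselective desilylation, since buffered HF·pyridine should remove the secondary tert-butyldimethylsilyl ether faster than the primary tert-butyldiphenylsilyl ether and does not ionise the acetal; the C8 configuration is retained because only the O–Si bond breaks.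

Step 11
Reactants: 17 (tert-butyldimethylsilyloxy)acetaldehyde; 18 1,1,1,3,3,3-hexafluoropropan-2-yl acrylate
Product: 19 hexafluoroisopropyl (3S)-4-[(tert-butyldimethylsilyl)oxy]-3-hydroxy-2-methylenebutanoate
Conditions: β-isocupreidine (10 mol%), DMF, −55 °C
Reagents that add atoms: none
Why: Catalytic asymmetric Morita–Baylis–Hillman reaction, in which the amine adds to the activated acrylate and the catalyst's phenolic hydroxyl directs the aldol step to one face of the aldehyde, should set the side-chain carbinol center in the sense known for this catalyst with aliphatic aldehydes (the descriptor is S because the silyloxymethyl group outranks the vinyl carbon).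

Step 12
Reactants: 19 hexafluoroisopropyl (3S)-4-[(tert-butyldimethylsilyl)oxy]-3-hydroxy-2-methylenebutanoate
Product: 20 hexafluoroisopropyl (3S)-3,4-bis[(tert-butyldimethylsilyl)oxy]-2-methylenebutanoate
Conditions: TBSOTf, 2,6-lutidine, CH2Cl2, −78 °C
Reagents that add atoms: tert-butyldimethylsilyl trifluoromethanesulfonate, CC(C)(C)[Si](C)(C)OS(=O)(=O)C(F)(F)F
Why: Silyl ether formation at the secondary allylic hydroxyl with a hindered base leaves the activated ester and the stereocenter untouched.

Step 13
Reactants: 20 hexafluoroisopropyl (3S)-3,4-bis[(tert-butyldimethylsilyl)oxy]-2-methylenebutanoate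
Product: 21 (3S)-3,4-bis[(tert-butyldimethylsilyl)oxy]-2-methylenebutanoic acid
Conditions: LiOH, THF/H2O, 0 °C; then 1 M HCl
Reagents that add atoms: lithium hydroxide, [Li+].[OH-]
Why: Saponification of the activated hexafluoroisopropyl ester is fast at 0 °C, so conjugate addition and loss of the β-silyloxy group should not compete; the stereocenter is not involved.

Step 14
Reactants: 16 C8 alcohol; 21 (3S)-3,4-bis[(tert-butyldimethylsilyl)oxy]-2-methylenebutanoic acid
Product: 22 C8 ester
Conditions: DCC, DMAP (cat.), CH2Cl2, 0 °C to rt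
Reagents that add atoms: none
Why: Steglich esterification acylates the equatorial C8 hydroxyl at oxygen, so C8 keeps its configuration and the side-chain center is not epimerisable.

Step 15
Reactants: 22 C8 ester
Product: 23 enal with C6 vinyl group (C7–C(=CH2)CHO)
Conditions: Zn dust, THF/H2O (4:1), 40 °C, ultrasound
Reagents that add atoms: none
Why: Bernet–Vasella reductive fragmentation, in which zinc inserts into the C–I bond and the organozinc expels the ring oxygen, should give the C5 vinyl group and, after collapse of the hemiacetal, the C12 aldehyde in one operation; the ring B stereocenters are not touched.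

Step 16
Reactants: 23 enal with C6 vinyl group
Product: 24 acrylic acid
Conditions: NaClO2, NaH2PO4, 2-methylbut-2-ene, t-BuOH/H2O, 0 °C to rt
Reagents that add atoms: sodium chlorite, [Na+].[O-]Cl=O
Why: Pinnick oxidation converts the α-methylene aldehyde into the acid without touching alkenes, esters or silyl ethers, the hypochlorite by-product being trapped by the added alkene; no stereocenter is affected.

Step 17
Reactants: 24 acrylic acid
Product: 25 tris-silyl ether of the target (ring A closed)
Conditions: second-generation Grubbs catalyst (5 mol%), CH2Cl2 (2 mM), 40 °C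
Reagents that add atoms: none
Why: Ring-closing olefin metathesis between the C5 vinyl group and the 1,1-disubstituted C4 alkene should close ring A as its trisubstituted C4=C5 alkene with loss of ethene, the trans ring fusion being already fixed by the diequatorial C1 and C6 substituents and the other 1,1-disubstituted alkenes being unable to form a ring of useful size with the vinyl group.

Step 18
Reactants: 25 tris-silyl ether of the target
Product: 26 (1S,6S,7R,8R)-8-{[(3S)-3,4-dihydroxy-2-methylenebutanoyl]oxy}-15-hydroxycadina-4,10(14),11(13)-trien-12-oic acid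
Conditions: Bu4NF, AcOH (1:1), THF, 0 °C to rt
Reagents that add atoms: none
Why: Global desilylation with buffered fluoride cleaves only O–Si bonds, and the acetic acid buffer should suppress lactonisation of the freed 4'-hydroxyl onto the side-chain ester; all stereocenters are retained.

Compound list
1 | 2-[(trimethylsilyl)methyl]prop-2-en-1-ol | C=C(CO)C[Si](C)(C)C | starting material
2 | tert-butyl(diphenyl)({2-[(trimethylsilyl)methyl]prop-2-en-1-yl}oxy)silane | C=C(CO[Si](c1ccccc1)(c1ccccc1)C(C)(C)C)C[Si](C)(C)C | intermediate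
3 | but-3-en-2-one | CC(=O)C=C | starting material
4 | 6-{[(tert-butyldiphenylsilyl)oxy]methyl}hept-6-en-2-one | CC(=O)CCCC(=C)CO[Si](c1ccccc1)(c1ccccc1)C(C)(C)C | intermediate
5 | lithium 6-{[(tert-butyldiphenylsilyl)oxy]methyl}hepta-1,6-dien-2-olate (kinetic enolate) | [Li+].[O-]C(=C)CCCC(=C)CO[Si](c1ccccc1)(c1ccccc1)C(C)(C)C | intermediate
6 | lithium (1Z)-7-{[(tert-butyldiphenylsilyl)oxy]methyl}-3-oxoocta-1,7-dien-1-olate | [Li+].[O-]/C=C\C(=O)CCCC(=C)CO[Si](c1ccccc1)(c1ccccc1)C(C)(C)C | intermediate
7 | (1E)-1-[(tert-butyldimethylsilyl)oxy]-7-{[(tert-butyldiphenylsilyl)oxy]methyl}octa-1,7-dien-3-one | CC(C)(C)[Si](C)(C)O/C=C/C(=O)CCCC(=C)CO[Si](c1ccccc1)(c1ccccc1)C(C)(C)C | intermediate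
8 | (1E,3Z)-1,3-bis[(tert-butyldimethylsilyl)oxy]-7-{[(tert-butyldiphenylsilyl)oxy]methyl}octa-1,3,7-triene | CC(C)(C)[Si](C)(C)O/C=C/C(O[Si](C)(C)C(C)(C)C)=C/CCC(=C)CO[Si](c1ccccc1)(c1ccccc1)C(C)(C)C | intermediate
9 | (−)-levoglucosenone, (1S,5R)-6,8-dioxabicyclo[3.2.1]oct-2-en-4-one | O=C1C=C[C@H]2CO[C@@H]1O2 | starting material
10 | endo Diels–Alder adduct: ring B (C8-OTBS, C9=C10 silyl enol ether, C1 chain) cis-fused at C6–C7 to the 1,6-anhydropyranos-2-ulose; H6 and H7 on the face of the bridge; C8–O cis to C11; C1 chain cis to C5 | O=C1[C@@H]2[C@H](O[Si](C)(C)C(C)(C)C)C=C(O[Si](C)(C)C(C)(C)C)[C@H](CCC(=C)CO[Si](c4ccccc4)(c4ccccc4)C(C)(C)C)[C@@H]2[C@H]3CO[C@@H]1O3 | intermediate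
11 | all-cis diketone: as 10 with C10 ketone; C1 chain still cis to C5 (axial) | O=C1[C@@H]2[C@H](O[Si](C)(C)C(C)(C)C)CC(=O)[C@H](CCC(=C)CO[Si](c4ccccc4)(c4ccccc4)C(C)(C)C)[C@@H]2[C@H]3CO[C@@H]1O3 | intermediate
12 | diketone with C1 chain trans to C5 (C1, C6, C7, C8 as in 26) | O=C1[C@@H]2[C@H](O[Si](C)(C)C(C)(C)C)CC(=O)[C@@H](CCC(=C)CO[Si](c4ccccc4)(c4ccccc4)C(C)(C)C)[C@@H]2[C@H]3CO[C@@H]1O3 | intermediate
13 | bis-methylene acetal: C10=C14 and C11=C13 exocyclic alkenes; C8-OTBS; 1,6-anhydro acetal intact | C=C1[C@@H]2[C@H](O[Si](C)(C)C(C)(C)C)CC(=C)[C@@H](CCC(=C)CO[Si](c4ccccc4)(c4ccccc4)C(C)(C)C)[C@@H]2[C@H]3CO[C@@H]1O3 | intermediate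
14 | methyl pyranoside: C12(H)(OMe)–O–C5(H)(CH2OH) ring across C6/C7; C8-OTBS; anomeric mixture | C=C1[C@@H]2[C@H](O[Si](C)(C)C(C)(C)C)CC(=C)[C@@H](CCC(=C)CO[Si](c3ccccc3)(c3ccccc3)C(C)(C)C)[C@@H]2[C@@H](CO)OC1OC | intermediate
15 | primary iodide: as 14 with C5-CH2I | C=C1[C@@H]2[C@H](O[Si](C)(C)C(C)(C)C)CC(=C)[C@@H](CCC(=C)CO[Si](c3ccccc3)(c3ccccc3)C(C)(C)C)[C@@H]2[C@@H](CI)OC1OC | intermediate
16 | C8 alcohol: as 15 with free equatorial C8-OH | C=C1[C@@H]2[C@H](O)CC(=C)[C@@H](CCC(=C)CO[Si](c3ccccc3)(c3ccccc3)C(C)(C)C)[C@@H]2[C@@H](CI)OC1OC | intermediate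
17 | (tert-butyldimethylsilyloxy)acetaldehyde | CC(C)(C)[Si](C)(C)OCC=O | starting material
18 | 1,1,1,3,3,3-hexafluoropropan-2-yl acrylate | C=CC(=O)OC(C(F)(F)F)C(F)(F)F | starting material
19 | hexafluoroisopropyl (3S)-4-[(tert-butyldimethylsilyl)oxy]-3-hydroxy-2-methylenebutanoate | C=C(C(=O)OC(C(F)(F)F)C(F)(F)F)[C@H](O)CO[Si](C)(C)C(C)(C)C | intermediate
20 | hexafluoroisopropyl (3S)-3,4-bis[(tert-butyldimethylsilyl)oxy]-2-methylenebutanoate | C=C(C(=O)OC(C(F)(F)F)C(F)(F)F)[C@H](O[Si](C)(C)C(C)(C)C)CO[Si](C)(C)C(C)(C)C | intermediate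
21 | (3S)-3,4-bis[(tert-butyldimethylsilyl)oxy]-2-methylenebutanoic acid | C=C(C(=O)O)[C@H](O[Si](C)(C)C(C)(C)C)CO[Si](C)(C)C(C)(C)C | intermediate
22 | C8 ester of 16 with acid 21 | C=C1[C@@H]2[C@H](OC(=O)C(=C)[C@H](O[Si](C)(C)C(C)(C)C)CO[Si](C)(C)C(C)(C)C)CC(=C)[C@@H](CCC(=C)CO[Si](c3ccccc3)(c3ccccc3)C(C)(C)C)[C@@H]2[C@@H](CI)OC1OC | intermediate
23 | enal: monocyclic ring B with C7–C(=CH2)CHO (axial), C6 vinyl, C1 chain, C10 methylene, C8 ester; stereocenters as in 26 | C=C(C=O)[C@H]1[C@@H](C=C)[C@H](CCC(=C)CO[Si](c2ccccc2)(c2ccccc2)C(C)(C)C)C(=C)C[C@H]1OC(=O)C(=C)[C@H](O[Si](C)(C)C(C)(C)C)CO[Si](C)(C)C(C)(C)C | intermediate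
24 | acrylic acid: as 23 with C12 carboxylic acid | C=C(C(=O)O)[C@H]1[C@@H](C=C)[C@H](CCC(=C)CO[Si](c2ccccc2)(c2ccccc2)C(C)(C)C)C(=C)C[C@H]1OC(=O)C(=C)[C@H](O[Si](C)(C)C(C)(C)C)CO[Si](C)(C)C(C)(C)C | intermediate
25 | 15-O-TBDPS, 3',4'-bis-O-TBS ether of 26 (trans-fused rings A and B) | C=C(C(=O)O)[C@H]1[C@H]2C=C(CO[Si](c3ccccc3)(c3ccccc3)C(C)(C)C)CC[C@@H]2C(=C)C[C@H]1OC(=O)C(=C)[C@H](O[Si](C)(C)C(C)(C)C)CO[Si](C)(C)C(C)(C)C | intermediate
26 | (1S,6S,7R,8R)-8-{[(3S)-3,4-dihydroxy-2-methylenebutanoyl]oxy}-15-hydroxycadina-4,10(14),11(13)-trien-12-oic acid | C=C(C(=O)O)[C@H]1[C@H]2C=C(CO)CC[C@@H]2C(=C)C[C@H]1OC(=O)C(=C)[C@H](O)CO | target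

Total step count: 18 steps. Longest linear sequence: 15 steps (steps 1–10 and 14–18); steps 11–13 make the side-chain acid.

Steps most likely to fail:

First, step 5. The endo preference may be eroded, because in the endo transition state the outside chain at C1 is nearly eclipsed with the bulky C5 of the sugar ring; passage through the exo transition state would give the C8 epimer with C1 already correct. In that case the exo adduct F1, formed from 8 and 9 under the same conditions, would be carried through the same operations without the base treatment: acid hydrolysis to diketone F2, Lombardo methylenation to F3, methanolysis to F4, iodination to F5 and HF·pyridine to the axial C8 alcohol F6. The ester would then be installed with inversion by a Mitsunobu reaction of F6 with acid 21 (PPh3, diisopropyl azodicarboxylate, toluene), which comes back to the route at 22.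

Second, step 6. E1cB loss of the C8 silanolate from the β-silyloxy ketone may compete with enolisation towards C1. Setting out from 10, the elimination would then be made deliberate (CF3CO2H, CH2Cl2) to give enone F7, in which C1 equilibrates with no leaving group in the β-position. Copper-catalysed conjugate borylation (B2pin2, CuCl, NaOtBu, MeOH, THF), expected anti to the axial C7 substituent, would give boronate F8; oxidation (NaBO3, THF/H2O) would give hydroxy ketone F9 and silylation (TBSOTf, 2,6-lutidine) diketone F2. From F2 the sequence F3, F4, F5, F6 and the Mitsunobu esterification described above would return to the route at 22.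

Third, step 8. Under acid the allylic oxocarbenium ion may be captured at the exocyclic carbon, or the 1,1-disubstituted alkenes may migrate into the ring. Setting out from 13, the bicyclic acetal would instead be opened reductively with DIBAL-H (CH2Cl2, −78 to 0 °C; hydride delivered to C12 after coordination of the bridge oxygen) to give tetrahydropyranylmethanol F10. Iodination would give F11, HF·pyridine the C8 alcohol F12, and Steglich esterification with 21 the ester F13. Zinc fragmentation of F13 would open the ring to the vinyl-substituted allylic alcohol F14, and oxidation with MnO2 (CH2Cl2) would come back to the route at 23.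

Further compounds
F1 | step 5 | exo cycloadduct: as 10 but C8–OTBS trans to C11 and C1 chain trans to C5 | O=C1[C@@H]2[C@@H](O[Si](C)(C)C(C)(C)C)C=C(O[Si](C)(C)C(C)(C)C)[C@@H](CCC(=C)CO[Si](c4ccccc4)(c4ccccc4)C(C)(C)C)[C@@H]2[C@H]3CO[C@@H]1O3
F2 | step 5 | C8 epimer of diketone 12 | O=C1[C@@H]2[C@@H](O[Si](C)(C)C(C)(C)C)CC(=O)[C@@H](CCC(=C)CO[Si](c4ccccc4)(c4ccccc4)C(C)(C)C)[C@@H]2[C@H]3CO[C@@H]1O3
F3 | step 5 | C8 epimer of bis-methylene acetal 13 | C=C1[C@@H]2[C@@H](O[Si](C)(C)C(C)(C)C)CC(=C)[C@@H](CCC(=C)CO[Si](c4ccccc4)(c4ccccc4)C(C)(C)C)[C@@H]2[C@H]3CO[C@@H]1O3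
F4 | step 5 | C8 epimer of methyl pyranoside 14 | C=C1[C@@H]2[C@@H](O[Si](C)(C)C(C)(C)C)CC(=C)[C@@H](CCC(=C)CO[Si](c3ccccc3)(c3ccccc3)C(C)(C)C)[C@@H]2[C@@H](CO)OC1OC
F5 | step 5 | C8 epimer of iodide 15 | C=C1[C@@H]2[C@@H](O[Si](C)(C)C(C)(C)C)CC(=C)[C@@H](CCC(=C)CO[Si](c3ccccc3)(c3ccccc3)C(C)(C)C)[C@@H]2[C@@H](CI)OC1OC
F6 | step 5 | C8 epimer of alcohol 16 (axial hydroxyl) | C=C1[C@@H]2[C@@H](O)CC(=C)[C@@H](CCC(=C)CO[Si](c3ccccc3)(c3ccccc3)C(C)(C)C)[C@@H]2[C@@H](CI)OC1OC
F7 | step 6 | enone: C8=C9 conjugated to the C10 ketone, C11 ketone, C1 chain trans to C5 | O=C1[C@@H]2C=CC(=O)[C@@H](CCC(=C)CO[Si](c4ccccc4)(c4ccccc4)C(C)(C)C)[C@@H]2[C@H]3CO[C@@H]1O3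
F8 | step 6 | C8 pinacol boronate (boron trans to C11) of the diketone | O=C1[C@@H]2[C@@H](B4OC(C)(C)C(C)(C)O4)CC(=O)[C@@H](CCC(=C)CO[Si](c5ccccc5)(c5ccccc5)C(C)(C)C)[C@@H]2[C@H]3CO[C@@H]1O3
F9 | step 6 | C8 hydroxy diketone (hydroxyl trans to C11) | O=C1[C@@H]2[C@@H](O)CC(=O)[C@@H](CCC(=C)CO[Si](c4ccccc4)(c4ccccc4)C(C)(C)C)[C@@H]2[C@H]3CO[C@@H]1O3
F10 | step 8 | tetrahydropyranylmethanol: as 14 but C12 is a ring CH2 | C=C1[C@@H]2[C@H](O[Si](C)(C)C(C)(C)C)CC(=C)[C@@H](CCC(=C)CO[Si](c3ccccc3)(c3ccccc3)C(C)(C)C)[C@@H]2[C@@H](CO)OC1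
F11 | step 8 | iodide of F10 | C=C1[C@@H]2[C@H](O[Si](C)(C)C(C)(C)C)CC(=C)[C@@H](CCC(=C)CO[Si](c3ccccc3)(c3ccccc3)C(C)(C)C)[C@@H]2[C@@H](CI)OC1
F12 | step 8 | C8 alcohol of F11 | C=C1[C@@H]2[C@H](O)CC(=C)[C@@H](CCC(=C)CO[Si](c3ccccc3)(c3ccccc3)C(C)(C)C)[C@@H]2[C@@H](CI)OC1
F13 | step 8 | C8 ester of F12 with acid 21 | C=C1[C@@H]2[C@H](OC(=O)C(=C)[C@H](O[Si](C)(C)C(C)(C)C)CO[Si](C)(C)C(C)(C)C)CC(=C)[C@@H](CCC(=C)CO[Si](c3ccccc3)(c3ccccc3)C(C)(C)C)[C@@H]2[C@@H](CI)OC1
F14 | step 8 | allylic alcohol: as 23 with C12 as CH2OH | C=C(CO)[C@H]1[C@@H](C=C)[C@H](CCC(=C)CO[Si](c2ccccc2)(c2ccccc2)C(C)(C)C)C(=C)C[C@H]1OC(=O)C(=C)[C@H](O[Si](C)(C)C(C)(C)C)CO[Si](C)(C)C(C)(C)C
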